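Start with a division: target formed over enzyme charged gives the turnovers each enzyme has made. You have to choose which flask to charge next, and that count is what I would choose by.

all flasks: starting material 20 mM; added ligand 1.1 µM

|  | second substrate | enzyme | remark | time |
|---|---|---|---|---|
| north-west | 18 mM (fed, over 2.0 min) | 1.8 µM | run made earlier |  |
| west | 18 mM (fed, over 2.0 min) | 3 µM | run made earlier |  |
| Friday's | 18.0 mM | 1.2 µM | everything together at the start | 2.0 min |
| Monday's | 18.0 mM (fed, over 2.0 min) | 2.0 µM |  | 2.0 min |

- north-west (time / s: target / %, starting material / %): 10.0: 0, 98; 12.0: 0, 100; 20.0: 3, 97; 40.0: 7, 95; 60.0: 8, 89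
- west (time / s: target / %, starting material / %): 10.0: 3, 100; 20.0: 1, 96; 30.0: 3, 96; 40.0: 6, 92; 50.0: 10, 90; 60.0: 14, 85

(standard deviation of a reading: 1.5 percentage points)



- which of the two ends with the higher amount of target, in percent of the starting material charged ("neither" if they lie within 2 percentage points) (Friday's / Monday's / neither)
- target at the end, in percent of the starting material charged, Friday's
- target at the end, in percent of the starting material charged, Monday's

At 60.0 s the north-west run holds 8 % of target on 1.8 µM of enzyme, which is 889 turnovers. The west run, at 60.0 s, holds 14 % on 3 µM, which is 933. Each reading scatters by 1.5 percentage points, so I take these as one value: the turnover count n, target made per enzyme charged at that point of the feed, n = 911.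

How does n grow? In the west run the readings of target rise by a factor of 4.67 from 30.0 s to 60.0 s, a rough figure given their scatter, and the square of the time ratio is 4.00. So I let the count follow the area under the curve of second substrate against time.

Monday's, fed throughout, has 4.00 times the area of that point, giving 3640 turnovers. Friday's, with everything in at the start, has 8.00 times it, giving 7290.

Multiplied by the enzyme, that is 43.7 % for Friday's and 36.4 % for Monday's, with starting material held at its charge and second substrate at what has gone in. Both fall as target forms, so I expect less in both flasks. Monday's has 1.67 times the enzyme, but on this count Friday's gets twice the turnovers per enzyme, so I would charge Friday's, which my reckoning puts ahead.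

The forecast also says Friday's, with 31 % (20 % to 37 %) for Friday's and 27 % (22 % to 32 %) for Monday's. Both lie lower than mine, and for Friday's it warns of “partial ligand poisoning at low enzyme”.

Friday's ends with 39.4 % of target and Monday's with 31.2 %, so Friday's has more, and Friday's stands above the forecast's top of 37 %.

    starting material + enzyme ⇌ starting complex (K = 59.0 M⁻¹, k = 1.08 × 10⁶ M⁻¹ s⁻¹)
    second substrate + starting complex ⇌ ternary complex (K = 650 M⁻¹, k = 57800 M⁻¹ s⁻¹)
    ternary complex → enzyme + target (k = 173 s⁻¹)
    2 starting material → self-condensation product (k = 0.00403 M⁻¹ s⁻¹)
    2 enzyme ⇌ resting dimer, settled at all times (K = 1.24 × 10⁷ M⁻¹)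
    enzyme + added ligand ⇌ idle complex, settled at all times (K = 2.20 × 10⁵ M⁻¹)

At the end of Friday's the resting dimer, an off-cycle resting state, holds 53.6 % of the catalyst charged. In turnovers, Friday's reached 6560 against my 7290, and Monday's 3120 against my 3640. For the neighbour flask like Friday's but with 7.2 mM of second substrate, the count scaled to that charge gives 2920 turnovers, and that flask made 3200.

All runs come from a simulation for substances that don't exist; the scatter is artificial.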